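**Retrosynthetic overview**
- The target is reached from the 3,19-diol butenolide by functional-group work only: acetylation of the C19 hydroxyl and radical removal of the C3 hydroxyl.
- Key disconnection C12–C13: a C12 aldehyde is joined to the β-carbon of 2(5H)-furanone, used as a nucleophile (a phosphonium ylide, i.e. a homoenolate equivalent). Wittig olefination followed by alkene migration leaves C12 as CH2.
- The C12 aldehyde comes from andrographolide by oxidative excision of C13–C16 at the C12=C13 bond.
- No ring is built: rings A and B (trans-decalin) come intact from andrographolide, and the butenolide ring comes intact from 2(5H)-furanone.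

Assumption: andrographolide (bulk isolate of Andrographis paniculata) counts as a cheap commercial starting material; it supplies C4, C5, C9 and C10 in the target configuration, and none of these centres is epimerisable in the route.

Step 1
Reactants: 1 andrographolide
Product: 2 (3R,4R,5S,9R,10S)-3,19-dihydroxy-13,14,15,16-tetranorlabd-8(17)-en-12-al
Conditions: KMnO4 (2 equiv), THF/H2O 10:1, −10 °C, 20 min
Reagents that add atoms: potassium permanganate, [K+].[O-][Mn](=O)(=O)=O
Why: Permanganate oxidative cleavage; the polarised, conjugated C12=C13 bond of the alkylidene lactone should take up permanganate faster than the hindered, unactivated 8(17)-methylene, the cyclic manganate ester beside the lactone carbonyl collapses to the C12 aldehyde, the alcohols are inert at this temperature and no stereocentre is touched.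

Step 2
Reactants: 2 (3R,4R,5S,9R,10S)-3,19-dihydroxy-13,14,15,16-tetranorlabd-8(17)-en-12-al; 3 furan-2(5H)-one
Product: 8 (3R,4R,5S,9R,10S)-3,19-dihydroxylabda-8(17),13-dien-15,16-olide, via phosphonium triflate 4 (not isolated), via phosphorus ylide 5 (not isolated), via silyl dienol ether 6 (not isolated), via exocyclic-alkene lactone 7 (not isolated)
Conditions: 3 (2.6 equiv), PPh3 (2.6 equiv), TBSOTf (2.5 equiv), THF, 23 °C, 2 h; n-BuLi (2.5 equiv), −78 °C; then 2, −78 → 0 °C; 1 M aq HCl, 0 °C; crude + DBU (0.2 equiv), CH2Cl2, 23 °C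
Reagents that add atoms: triphenylphosphine, c1ccc(cc1)P(c1ccccc1)c1ccccc1 (atoms held only in 4 and 5); tert-butyldimethylsilyl trifluoromethanesulfonate, CC(C)(C)[Si](C)(C)OS(=O)(=O)C(F)(F)F (atoms held only in 4, 5 and 6)
Why: Proposed new method: TBSOTf-assisted 1,4-addition of PPh3 to the butenolide should give the ketene silyl acetal phosphonium salt 4, whose lactone α-position is locked as the silyl acetal so that n-BuLi can only form the C4 ylide 5 (the butenolide β-carbon made nucleophilic); Wittig olefination of the unhindered aldehyde of 2 forms C12=C13, acid hydrolysis of 6 returns the lactone, and DBU moves the exocyclic alkene of 7 into conjugation so that C12 ends as CH2 with no new stereocentre (the excess ylide covers the two free hydroxyls); the closest known reaction type is the phosphoniosilylation–Wittig β-functionalisation of cyclic enones (enone to 3-alkyl-2-enone), here extended to an unsaturated lactone, together with the phosphine–maleate tandem Michael/Wittig olefination.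

Step 3
Reactants: 8 (3R,4R,5S,9R,10S)-3,19-dihydroxylabda-8(17),13-dien-15,16-olide
Product: 9 (3R,4R,5S,9R,10S)-19-acetoxy-3-hydroxylabda-8(17),13-dien-15,16-olide
Conditions: AcCl (1.1 equiv), 2,4,6-collidine, CH2Cl2, −78 °C
Reagents that add atoms: acetyl chloride, CC(Cl)=O
Why: Selective O-acylation of a primary alcohol in a 1,3-diol; with the weak hindered base at low temperature the primary C19 hydroxyl reacts well before the secondary C3 hydroxyl, as in the known C19-selective silylation and tritylation of this diol, and the butenolide is untouched.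

Step 4
Reactants: 9 (3R,4R,5S,9R,10S)-19-acetoxy-3-hydroxylabda-8(17),13-dien-15,16-olide
Product: 10 (3R,4R,5S,9R,10S)-19-acetoxy-3-(phenoxycarbonothioyloxy)labda-8(17),13-dien-15,16-olide
Conditions: PhOC(S)Cl (1.5 equiv), pyridine, DMAP (cat.), CH2Cl2, 0 → 23 °C
Reagents that add atoms: O-phenyl chlorothionoformate, S=C(Cl)Oc1ccccc1
Why: Thionocarbonate formation on the only free hydroxyl (DMAP-catalysed acyl transfer) installs the radical leaving group; acetate, butenolide and alkene do not react.

Step 5
Reactants: 10 (3R,4R,5S,9R,10S)-19-acetoxy-3-(phenoxycarbonothioyloxy)labda-8(17),13-dien-15,16-olide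
Product: 11 (4R,5S,9R,10S)-19-acetoxylabda-8(17),13-dien-15,16-olide (ent-labdane series, CNP0189477.2)
Conditions: Bu3SnH (2 equiv), AIBN (0.2 equiv), toluene, 100 °C
Reagents that add atoms: none
Why: Barton–McCombie deoxygenation; the stannyl radical adds to C=S, the secondary C3 radical is released and quenched by Bu3SnH, C3 becomes CH2 (its stereocentre disappears), and the radical has no alkene within cyclisation range, so the 8(17)-methylene, butenolide and acetate survive.

**Compound list**
1 | andrographolide, (3E,4S)-3-{2-[(1R,4aS,5R,6R,8aS)-6-hydroxy-5-(hydroxymethyl)-5,8a-dimethyl-2-methylidenedecahydronaphthalen-1-yl]ethylidene}-4-hydroxyoxolan-2-one | C=C1CC[C@@H]2[C@](C)(CO)[C@H](O)CC[C@@]2(C)[C@@H]1C/C=C1/C(=O)OC[C@H]1O | starting material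
2 | (3R,4R,5S,9R,10S)-3,19-dihydroxy-13,14,15,16-tetranorlabd-8(17)-en-12-al (ent-labdane decalin carrying CH2CHO at C9) | C=C1CC[C@@H]2[C@](C)(CO)[C@H](O)CC[C@@]2(C)[C@@H]1CC=O | intermediate
3 | furan-2(5H)-one | O=C1OCC=C1 | starting material
4 | [5-(tert-butyldimethylsilyloxy)-2,3-dihydrofuran-3-yl]triphenylphosphonium trifluoromethanesulfonate (racemic) | CC(C)(C)[Si](C)(C)OC1=CC(CO1)[P+](c1ccccc1)(c1ccccc1)c1ccccc1.[O-]S(=O)(=O)C(F)(F)F | intermediate
5 | tert-butyldimethyl{[4-(triphenyl-λ5-phosphanylidene)-4,5-dihydrofuran-2-yl]oxy}silane | CC(C)(C)[Si](C)(C)OC1=CC(CO1)=P(c1ccccc1)(c1ccccc1)c1ccccc1 | intermediate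
6 | (3R,4R,5S,9R,10S)-15-(tert-butyldimethylsilyloxy)-15,16-epoxylabda-8(17),12,14-triene-3,19-diol (12E/Z mixture) | C=C1CC[C@@H]2[C@](C)(CO)[C@H](O)CC[C@@]2(C)[C@@H]1CC=C1COC(O[Si](C)(C)C(C)(C)C)=C1 | intermediate
7 | (3R,4R,5S,9R,10S)-3,19-dihydroxylabda-8(17),12-dien-15,16-olide (12E/Z mixture) | C=C1CC[C@@H]2[C@](C)(CO)[C@H](O)CC[C@@]2(C)[C@@H]1CC=C1COC(=O)C1 | intermediate
8 | (3R,4R,5S,9R,10S)-3,19-dihydroxylabda-8(17),13-dien-15,16-olide | C=C1CC[C@@H]2[C@](C)(CO)[C@H](O)CC[C@@]2(C)[C@@H]1CCC1=CC(=O)OC1 | intermediate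
9 | (3R,4R,5S,9R,10S)-19-acetoxy-3-hydroxylabda-8(17),13-dien-15,16-olide | C=C1CC[C@@H]2[C@](C)(COC(C)=O)[C@H](O)CC[C@@]2(C)[C@@H]1CCC1=CC(=O)OC1 | intermediate
10 | (3R,4R,5S,9R,10S)-19-acetoxy-3-(phenoxycarbonothioyloxy)labda-8(17),13-dien-15,16-olide | C=C1CC[C@@H]2[C@](C)(COC(C)=O)[C@H](OC(=S)Oc3ccccc3)CC[C@@]2(C)[C@@H]1CCC1=CC(=O)OC1 | intermediate
11 | (4R,5S,9R,10S)-19-acetoxylabda-8(17),13-dien-15,16-olide (ent-labdane series) | C=C1CC[C@@H]2[C@](C)(COC(C)=O)CCC[C@@]2(C)[C@@H]1CCC1=CC(=O)OC1 | target

**Count**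
Total steps: 5. Longest linear sequence: 5 (1 → 2 → 8 → 9 → 10 → 11).

**Steps most likely to fail, with fallbacks**

Step 2 is the main risk. The PPh3/TBSOTf adduct is established for enones but not for a lactone, so salt 4 may form poorly, and the ylide may enolise the aldehyde. The fallback sets out from 2 and comes back to the route at 8. PBu3 and dimethyl maleate (THF, 23 → 60 °C) form an ester-stabilised ylide in a tandem phospha-Michael/Wittig reaction and olefinate 2 to the dimethyl (E)-2-alkylidenesuccinate F1. LiOH (1 equiv, THF/H2O, 0 °C) saponifies the unconjugated ester to give the alkylidenesuccinic half-ester F2. i-Bu2AlH (−78 °C) reduces the conjugated ester of the lithium carboxylate to the allylic alcohol. Acid work-up closes the lactone 7, and DBU as in step 2 gives 8.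

Step 1 is the second risk: permanganate may also attack the 8(17)-methylene or over-oxidise the aldehyde. The fallback sets out from 1 and comes back at 8. Exhaustive ozonolysis (O3, CH2Cl2/MeOH, −78 °C; Me2S) cleaves both alkenes and gives the 8-oxo-17-nor keto-aldehyde F3. The step 2 protocol, which selects the aldehyde over the hindered ketone, then gives the 8-oxo-17-nor butenolide diol F6 by way of the 8-oxo silyl dienol ether F4 and the 8-oxo exocyclic-alkene lactone F5. Takai–Lombardo methylenation (Zn, CH2Br2, TiCl4, THF), which leaves the lactone alone, restores the 8(17)-methylene and gives 8.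

Step 3 is the third risk: the primary C19 hydroxyl is neopentyl and axial, so the diacetate or the 3-acetate may form. The fallback sets out from 8 and comes back at 11. 1,1'-Thiocarbonyldiimidazole (THF, 60 °C) ties the 1,3-diol into the 3,19-cyclic thionocarbonate F7. Bu3SnH/AIBN (toluene, 100 °C) opens it at the secondary C3–O bond, and aqueous KF work-up frees the C19 hydroxyl to give the 3-deoxy 19-alcohol F8. Ac2O/pyridine/DMAP then acetylates the only hydroxyl to give 11, so no selectivity is needed.

**Further compounds**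
F1 | step 2 | dimethyl (E)-2-alkylidenesuccinate (Wittig product of 2; C13 carries CO2Me and CH2CO2Me) | C=C1CC[C@@H]2[C@](C)(CO)[C@H](O)CC[C@@]2(C)[C@@H]1C/C=C(\CC(=O)OC)C(=O)OC
F2 | step 2 | alkylidenesuccinic half-ester (conjugated CO2Me kept, CH2CO2H free) | C=C1CC[C@@H]2[C@](C)(CO)[C@H](O)CC[C@@]2(C)[C@@H]1C/C=C(\CC(=O)O)C(=O)OC
F3 | step 1 | 8-oxo-17-nor keto-aldehyde (2 with C8=O in place of C8=CH2, ring configuration as in 2) | O=C1CC[C@@H]2[C@](C)(CO)[C@H](O)CC[C@@]2(C)[C@@H]1CC=O
F4 | step 1 | 8-oxo silyl dienol ether (8-oxo-17-nor analogue of 6) | O=C1CC[C@@H]2[C@](C)(CO)[C@H](O)CC[C@@]2(C)[C@@H]1CC=C1COC(O[Si](C)(C)C(C)(C)C)=C1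
F5 | step 1 | 8-oxo exocyclic-alkene lactone (8-oxo-17-nor analogue of 7) | O=C1CC[C@@H]2[C@](C)(CO)[C@H](O)CC[C@@]2(C)[C@@H]1CC=C1COC(=O)C1
F6 | step 1 | 8-oxo-17-nor butenolide diol (8-oxo-17-nor analogue of 8) | O=C1CC[C@@H]2[C@](C)(CO)[C@H](O)CC[C@@]2(C)[C@@H]1CCC1=CC(=O)OC1
F7 | step 3 | 3,19-cyclic thionocarbonate of 8 | C=C1CC[C@@H]2[C@](C)(COC(=S)O3)[C@H]3CC[C@@]2(C)[C@@H]1CCC1=CC(=O)OC1
F8 | step 3 | 3-deoxy 19-alcohol, (4R,5S,9R,10S)-19-hydroxylabda-8(17),13-dien-15,16-olide | C=C1CC[C@@H]2[C@](C)(CO)CCC[C@@]2(C)[C@@H]1CCC1=CC(=O)OC1
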